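**Retrosynthetic overview**
- The strategy rests on the dihydropyran ring. C2 is benzylic and para to the free OH of the 4-hydroxy-3-methoxyphenyl ring, so it can be the exocyclic carbon of a p-quinone methide. O1–C6=C5 is the enol of an aldehyde whose α-carbon C5 carries the benzofuran-2-yl group.
- The last ring bond, O1–C2, is therefore cut to an open-chain 2-(benzofuran-2-yl)pentanal with a free guaiacol, closed by oxidation and oxa-1,6-addition.
- The aldehyde carbon comes from a methoxymethylene Wittig reaction on a 2-acylbenzofuran. The acetyl group is carried as an aryl bromide until after the Wittig step (Stille coupling), and one acid treatment unveils aldehyde, acetyl and guaiacol together.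
- The furan ring of the benzofuran is made by Rap-Stoermer annulation of a chiral bromomethyl ketone with a salicylaldehyde. The single carbon stereocenter of the chain comes from an Evans propargylation.
- Ring order: furan ring of the benzofuran first (step 10), dihydropyran last (step 14).

Key step: step 14

Remark: the chain stereocenter keeps one spatial arrangement throughout. Its CIP descriptor is R in 9–11 and 23, and S in 12, 13, 17, 18, 20, 22 and at C3 of the ring, only because the ranking of its substituents changes.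
Remark: the benzofuran phenol is carried as a triisopropylsilyl ether, which should survive the basic steps and is removed by buffered fluoride at the end. The aldehyde α-carbon of 23 is a mixture of epimers that becomes sp2 in step 14.

**Step 1**
Reactants: 1 3-(4-hydroxy-3-methoxyphenyl)propanoic acid
Product: 3 3-[3-methoxy-4-(methoxymethoxy)phenyl]propanoic acid, via bis-MOM ester 2 (not isolated)
Conditions: MeOCH2Cl (2.5 equiv), iPr2NEt, CH2Cl2, 0 °C to rt; then LiOH, THF/H2O, rt; 1 M HCl to pH 4, 0 °C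
Reagents that add atoms: chloromethyl methyl ether, COCCl; lithium hydroxide, [Li+].[OH-]
Why: Phenol and acid are both O-alkylated (Williamson-type alkylation) and saponification then cleaves only the methoxymethyl ester, leaving the aryl acetal that is stable to every basic step ahead.

**Step 2**
Reactants: 3 3-[3-methoxy-4-(methoxymethoxy)phenyl]propanoic acid; 4 (4R)-4-benzyl-1,3-oxazolidin-2-one
Product: 6 (4R)-4-benzyl-3-{3-[3-methoxy-4-(methoxymethoxy)phenyl]propanoyl}-1,3-oxazolidin-2-one, via mixed pivalic anhydride 5 (not isolated)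
Conditions: Me3CCOCl, Et3N, THF, −20 °C; then 4, LiCl, rt
Reagents that add atoms: none
Why: N-acylation of the oxazolidinone by a mixed anhydride under LiCl/Et3N activation, with attack at the less hindered carbonyl of the anhydride.

**Step 3**
Reactants: 6 (4R)-4-benzyl-3-{3-[3-methoxy-4-(methoxymethoxy)phenyl]propanoyl}-1,3-oxazolidin-2-one; 7 3-bromoprop-1-yne
Product: 9 (4R)-4-benzyl-3-[(2R)-2-{[3-methoxy-4-(methoxymethoxy)phenyl]methyl}pent-4-ynoyl]-1,3-oxazolidin-2-one, via sodium Z-enolate 8 (not isolated)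
Conditions: NaN(SiMe3)2, THF, −78 °C; then 7 (3 equiv), −78 to −40 °C
Reagents that add atoms: none
Why: Evans asymmetric alkylation, in which propargyl bromide enters the chelated Z-enolate on the face opposite the benzyl group of the (R)-auxiliary and so sets the stereocenter that becomes C3 of the target.

**Step 4**
Reactants: 9 (4R)-4-benzyl-3-[(2R)-2-{[3-methoxy-4-(methoxymethoxy)phenyl]methyl}pent-4-ynoyl]-1,3-oxazolidin-2-one
Product: 10 (2R)-2-{[3-methoxy-4-(methoxymethoxy)phenyl]methyl}pent-4-yn-1-ol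
Conditions: LiBH4, H2O (1 equiv), THF, 0 °C
Reagents that add atoms: none
Why: Reductive cleavage of the imide at the exocyclic carbonyl by LiBH4, which does not enolise the stereocenter and leaves alkyne and acetal alone.

**Step 5**
Reactants: 10 (2R)-2-{[3-methoxy-4-(methoxymethoxy)phenyl]methyl}pent-4-yn-1-ol
Product: 11 (2R)-2-{[3-methoxy-4-(methoxymethoxy)phenyl]methyl}pent-4-yn-1-yl acetate
Conditions: Ac2O, pyridine, DMAP (cat.), CH2Cl2, 0 °C to rt
Reagents that add atoms: acetic anhydride, CC(=O)OC(C)=O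
Why: DMAP-catalysed acylation installs the primary acetate of the target early, which also keeps the oxygen from closing onto the bromoketone made later.

**Step 6**
Reactants: 11 (2R)-2-{[3-methoxy-4-(methoxymethoxy)phenyl]methyl}pent-4-yn-1-yl acetate
Product: 12 (2S)-5-bromo-2-{[3-methoxy-4-(methoxymethoxy)phenyl]methyl}pent-4-yn-1-yl acetate
Conditions: NBS (1.1 equiv), AgNO3 (10 mol%), acetone, rt, dark
Reagents that add atoms: N-bromosuccinimide, O=C1CCC(=O)N1Br
Why: Silver-catalysed bromination of the terminal alkyne through its silver acetylide, which in acetone without acid should be much faster than bromination of the alkoxyarene.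

**Step 7**
Reactants: 12 (2S)-5-bromo-2-{[3-methoxy-4-(methoxymethoxy)phenyl]methyl}pent-4-yn-1-yl acetate
Product: 13 (2S)-5-bromo-2-{[3-methoxy-4-(methoxymethoxy)phenyl]methyl}-4-oxopentyl acetate
Conditions: (XPhos)AuNTf2 (2 mol%), H2O (3 equiv), ClCH2CH2Cl, rt
Reagents that add atoms: water, O
Why: Gold-catalysed hydration of a 1-bromoalkyne, in which water adds at the carbon remote from bromine and gives the bromomethyl ketone without any electrophilic bromine source.

**Step 8**
Reactants: 14 4-bromo-2,5-dimethoxybenzaldehyde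
Product: 15 4-bromo-2,5-dihydroxybenzaldehyde
Conditions: BBr3 (3 equiv), CH2Cl2, −78 °C to rt; H2O
Reagents that add atoms: none
Why: Lewis-acid cleavage of both aryl methyl ethers by BBr3, which the aldehyde and the aryl bromide tolerate.

**Step 9**
Reactants: 15 4-bromo-2,5-dihydroxybenzaldehyde
Product: 16 4-bromo-2-hydroxy-5-{[tri(propan-2-yl)silyl]oxy}benzaldehyde
Conditions: iPr3SiCl (1.05 equiv), imidazole, CH2Cl2, 0 °C
Reagents that add atoms: chlorotri(propan-2-yl)silane, CC(C)[Si](Cl)(C(C)C)C(C)C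
Why: Regioselective silylation of the 5-hydroxyl, because the 2-hydroxyl is held in a hydrogen bond to the formyl group and is much less nucleophilic.

**Step 10**
Reactants: 13 (2S)-5-bromo-2-{[3-methoxy-4-(methoxymethoxy)phenyl]methyl}-4-oxopentyl acetate; 16 4-bromo-2-hydroxy-5-{[tri(propan-2-yl)silyl]oxy}benzaldehyde
Product: 18 (2S)-4-(6-bromo-5-{[tri(propan-2-yl)silyl]oxy}-1-benzofuran-2-yl)-2-{[3-methoxy-4-(methoxymethoxy)phenyl]methyl}-4-oxobutyl acetate, via aryloxymethyl ketone 17 (not isolated)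
Conditions: K2CO3, MeCN, 60 °C
Reagents that add atoms: none
Why: Rap-Stoermer annulation, in which the phenoxide displaces bromide and the activated OCH2 group then undergoes intramolecular aldol condensation with the ortho formyl group to close the furan ring.

**Step 11**
Reactants: 18 (2S)-4-(6-bromo-5-{[tri(propan-2-yl)silyl]oxy}-1-benzofuran-2-yl)-2-{[3-methoxy-4-(methoxymethoxy)phenyl]methyl}-4-oxobutyl acetate; 19 (methoxymethyl)triphenylphosphonium chloride
Product: 20 (2S)-4-(6-bromo-5-{[tri(propan-2-yl)silyl]oxy}-1-benzofuran-2-yl)-5-methoxy-2-{[3-methoxy-4-(methoxymethoxy)phenyl]methyl}pent-4-en-1-yl acetate (E/Z mixture)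
Conditions: 19 (2 equiv), KN(SiMe3)2, THF, 0 °C; then 18, −78 to 0 °C
Reagents that add atoms: none
Why: Wittig methoxymethylenation of the only ketone present (the acetyl group is still a bromide), with a salt-free ylide at low temperature to spare the primary acetate.

**Step 12**
Reactants: 20 (2S)-4-(6-bromo-5-{[tri(propan-2-yl)silyl]oxy}-1-benzofuran-2-yl)-5-methoxy-2-{[3-methoxy-4-(methoxymethoxy)phenyl]methyl}pent-4-en-1-yl acetate; 21 tributyl(1-ethoxyethenyl)stannane
Product: 22 (2S)-4-[6-(1-ethoxyethenyl)-5-{[tri(propan-2-yl)silyl]oxy}-1-benzofuran-2-yl]-5-methoxy-2-{[3-methoxy-4-(methoxymethoxy)phenyl]methyl}pent-4-en-1-yl acetate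
Conditions: 21 (1.5 equiv), Pd(PPh3)2Cl2 (5 mol%), toluene, 100 °C
Reagents that add atoms: none
Why: Stille coupling of the aryl bromide with the acetyl anion equivalent under neutral conditions that leave acetate, silyl ether, acetal and enol ether untouched.

**Step 13**
Reactants: 22 (2S)-4-[6-(1-ethoxyethenyl)-5-{[tri(propan-2-yl)silyl]oxy}-1-benzofuran-2-yl]-5-methoxy-2-{[3-methoxy-4-(methoxymethoxy)phenyl]methyl}pent-4-en-1-yl acetate
Product: 23 (2R)-4-(6-acetyl-5-{[tri(propan-2-yl)silyl]oxy}-1-benzofuran-2-yl)-2-[(4-hydroxy-3-methoxyphenyl)methyl]-5-oxopentyl acetate (both C4 epimers; as a pentanal, the 4R compound)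
Conditions: CF3CO2H/H2O/CH2Cl2 (10:1:40), 0 °C to rt
Reagents that add atoms: water, O
Why: Acid hydrolysis of both enol ethers to the aryl methyl ketone and the aldehyde and of the aryl methoxymethyl acetal to the guaiacol in one flask, under conditions with too little water to hydrolyse the primary acetate and too mild to cleave the aryl triisopropylsilyl ether.

**Step 14**
Reactants: 23 (2R)-4-(6-acetyl-5-{[tri(propan-2-yl)silyl]oxy}-1-benzofuran-2-yl)-2-[(4-hydroxy-3-methoxyphenyl)methyl]-5-oxopentyl acetate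
Product: 25 [(2R,3S)-5-(6-acetyl-5-{[tri(propan-2-yl)silyl]oxy}-1-benzofuran-2-yl)-2-(4-hydroxy-3-methoxyphenyl)-3,4-dihydro-2H-pyran-3-yl]methyl acetate, via p-quinone methide 24 (not isolated)
Conditions: Ag2O (1.5 equiv), 4 Å MS, CH2Cl2, rt, dark; then filtration and (PhO)2P(O)OH (5 mol%), 0 °C
Reagents that add atoms: none
Why: Proposed new method: Ag2O removes the phenolic hydrogen and one benzylic hydrogen of the guaiacol to give p-quinone methide 24, and the oxygen of the aldehyde enol, whose content is raised by conjugation with the benzofuran, adds to the methide carbon in an oxa-1,6-addition driven by rearomatisation; the closest known reaction types are the Ag2O-mediated oxidative cyclisation of 4-alkylguaiacols onto tethered hydroxyl groups in lignan chemistry and the acid-catalysed addition of oxygen nucleophiles to p-quinone methides. The dihydropyran closes in a 6-exo-trig mode at the exocyclic methide carbon, whereas attack through the enol carbon would need a cyclobutane. C2 is set relative to the existing C3 center by a chair-like transition state with the aryl and acetoxymethyl groups equatorial, and because the p-hydroxybenzylic C–O bond can reionise under the phosphoric acid, the trans (2R,3S) isomer should also be the thermodynamic one. Chemoselectivity for the guaiacol is secured by the silyl ether on the other phenol and by anhydrous conditions, under which Ag2O should leave the aldehyde alone. The oxidant is limited and the acid contact kept short and cold, because a second oxidation of the product, capture of the methide by benzofuran C3 or tautomerisation to the styrene would be irreversible. The aldehyde α-carbon becomes sp2, so both epimers of 23 converge on 25.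

**Step 15**
Reactants: 25 [(2R,3S)-5-(6-acetyl-5-{[tri(propan-2-yl)silyl]oxy}-1-benzofuran-2-yl)-2-(4-hydroxy-3-methoxyphenyl)-3,4-dihydro-2H-pyran-3-yl]methyl acetate
Product: 26 [(2R,3S)-5-(6-acetyl-5-hydroxy-1-benzofuran-2-yl)-2-(4-hydroxy-3-methoxyphenyl)-3,4-dihydro-2H-pyran-3-yl]methyl acetate (propolis-benzofuran A)
Conditions: Bu4NF/AcOH (1:1), THF, 0 °C
Reagents that add atoms: none
Why: Fluoride cleaves the aryl silyl ether, which the ortho acetyl group activates, while the acetic acid buffer keeps the liberated phenoxide from attacking the primary acetate and leaves the enol ether and both stereocenters untouched (silyl ether deprotection).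

**Compound list**
1 | 3-(4-hydroxy-3-methoxyphenyl)propanoic acid | COc1cc(CCC(=O)O)ccc1O | starting material
2 | methoxymethyl 3-[3-methoxy-4-(methoxymethoxy)phenyl]propanoate | COCOC(=O)CCc1ccc(OCOC)c(OC)c1 | intermediate
3 | 3-[3-methoxy-4-(methoxymethoxy)phenyl]propanoic acid | COCOc1ccc(CCC(=O)O)cc1OC | intermediate
4 | (4R)-4-benzyl-1,3-oxazolidin-2-one | O=C1N[C@H](Cc2ccccc2)CO1 | starting material
5 | 2,2-dimethylpropanoic 3-[3-methoxy-4-(methoxymethoxy)phenyl]propanoic anhydride | COCOc1ccc(CCC(=O)OC(=O)C(C)(C)C)cc1OC | intermediate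
6 | (4R)-4-benzyl-3-{3-[3-methoxy-4-(methoxymethoxy)phenyl]propanoyl}-1,3-oxazolidin-2-one | COCOc1ccc(CCC(=O)N2[C@H](Cc3ccccc3)COC2=O)cc1OC | intermediate
7 | 3-bromoprop-1-yne (propargyl bromide) | C#CCBr | starting material
8 | sodium (Z)-enolate of 6 | COCOc1ccc(C/C=C(\[O-])N2[C@H](Cc3ccccc3)COC2=O)cc1OC.[Na+] | intermediate
9 | (4R)-4-benzyl-3-[(2R)-2-{[3-methoxy-4-(methoxymethoxy)phenyl]methyl}pent-4-ynoyl]-1,3-oxazolidin-2-one | C#CC[C@H](Cc1ccc(OCOC)c(OC)c1)C(=O)N1[C@H](Cc2ccccc2)COC1=O | intermediate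
10 | (2R)-2-{[3-methoxy-4-(methoxymethoxy)phenyl]methyl}pent-4-yn-1-ol | C#CC[C@H](Cc1ccc(OCOC)c(OC)c1)CO | intermediate
11 | (2R)-2-{[3-methoxy-4-(methoxymethoxy)phenyl]methyl}pent-4-yn-1-yl acetate | C#CC[C@H](Cc1ccc(OCOC)c(OC)c1)COC(C)=O | intermediate
12 | (2S)-5-bromo-2-{[3-methoxy-4-(methoxymethoxy)phenyl]methyl}pent-4-yn-1-yl acetate | BrC#CC[C@H](Cc1ccc(OCOC)c(OC)c1)COC(C)=O | intermediate
13 | (2S)-5-bromo-2-{[3-methoxy-4-(methoxymethoxy)phenyl]methyl}-4-oxopentyl acetate | BrCC(=O)C[C@H](Cc1ccc(OCOC)c(OC)c1)COC(C)=O | intermediate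
14 | 4-bromo-2,5-dimethoxybenzaldehyde | COc1cc(C=O)c(OC)cc1Br | starting material
15 | 4-bromo-2,5-dihydroxybenzaldehyde | O=Cc1cc(O)c(Br)cc1O | intermediate
16 | 4-bromo-2-hydroxy-5-{[tri(propan-2-yl)silyl]oxy}benzaldehyde | CC(C)[Si](Oc1cc(C=O)c(O)cc1Br)(C(C)C)C(C)C | intermediate
17 | (2S)-5-(5-bromo-2-formyl-4-{[tri(propan-2-yl)silyl]oxy}phenoxy)-2-{[3-methoxy-4-(methoxymethoxy)phenyl]methyl}-4-oxopentyl acetate | O=Cc1cc(O[Si](C(C)C)(C(C)C)C(C)C)c(Br)cc1OCC(=O)C[C@H](Cc1ccc(OCOC)c(OC)c1)COC(C)=O | intermediate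
18 | (2S)-4-(6-bromo-5-{[tri(propan-2-yl)silyl]oxy}-1-benzofuran-2-yl)-2-{[3-methoxy-4-(methoxymethoxy)phenyl]methyl}-4-oxobutyl acetate | O=C(C[C@H](Cc1ccc(OCOC)c(OC)c1)COC(C)=O)c1cc2cc(O[Si](C(C)C)(C(C)C)C(C)C)c(Br)cc2o1 | intermediate
19 | (methoxymethyl)triphenylphosphonium chloride | COC[P+](c1ccccc1)(c1ccccc1)c1ccccc1.[Cl-] | starting material
20 | (2S)-4-(6-bromo-5-{[tri(propan-2-yl)silyl]oxy}-1-benzofuran-2-yl)-5-methoxy-2-{[3-methoxy-4-(methoxymethoxy)phenyl]methyl}pent-4-en-1-yl acetate (E/Z mixture) | COC=C(C[C@H](Cc1ccc(OCOC)c(OC)c1)COC(C)=O)c1cc2cc(O[Si](C(C)C)(C(C)C)C(C)C)c(Br)cc2o1 | intermediate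
21 | tributyl(1-ethoxyethenyl)stannane | CCCC[Sn](CCCC)(CCCC)C(=C)OCC | starting material
22 | (2S)-4-[6-(1-ethoxyethenyl)-5-{[tri(propan-2-yl)silyl]oxy}-1-benzofuran-2-yl]-5-methoxy-2-{[3-methoxy-4-(methoxymethoxy)phenyl]methyl}pent-4-en-1-yl acetate (E/Z mixture) | C=C(OCC)c1cc2oc(C(=COC)C[C@H](Cc3ccc(OCOC)c(OC)c3)COC(C)=O)cc2cc1O[Si](C(C)C)(C(C)C)C(C)C | intermediate
23 | (2R)-4-(6-acetyl-5-{[tri(propan-2-yl)silyl]oxy}-1-benzofuran-2-yl)-2-[(4-hydroxy-3-methoxyphenyl)methyl]-5-oxopentyl acetate (C4 epimers) | O=CC(C[C@H](Cc1ccc(O)c(OC)c1)COC(C)=O)c1cc2cc(O[Si](C(C)C)(C(C)C)C(C)C)c(C(C)=O)cc2o1 | intermediate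
24 | (2R)-4-(6-acetyl-5-{[tri(propan-2-yl)silyl]oxy}-1-benzofuran-2-yl)-2-[(3-methoxy-4-oxocyclohexa-2,5-dien-1-ylidene)methyl]-5-oxopentyl acetate | COC1=CC(=C[C@H](COC(C)=O)CC(C=O)c2cc3cc(O[Si](C(C)C)(C(C)C)C(C)C)c(C(C)=O)cc3o2)C=CC1=O | intermediate
25 | [(2R,3S)-5-(6-acetyl-5-{[tri(propan-2-yl)silyl]oxy}-1-benzofuran-2-yl)-2-(4-hydroxy-3-methoxyphenyl)-3,4-dihydro-2H-pyran-3-yl]methyl acetate | COc1cc([C@@H]2OC=C(c3cc4cc(O[Si](C(C)C)(C(C)C)C(C)C)c(C(C)=O)cc4o3)C[C@H]2COC(C)=O)ccc1O | intermediate
26 | [(2R,3S)-5-(6-acetyl-5-hydroxy-1-benzofuran-2-yl)-2-(4-hydroxy-3-methoxyphenyl)-3,4-dihydro-2H-pyran-3-yl]methyl acetate (propolis-benzofuran A) | COc1cc([C@@H]2OC=C(c3cc4cc(O)c(C(C)=O)cc4o3)C[C@H]2COC(C)=O)ccc1O | target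

**Step count**
Total: 15 steps. Longest linear sequence: 13 steps (steps 1 to 7 and 10 to 15); steps 8 and 9 form the short branch.

**Steps most likely to fail**

Step 14. The enol oxygen may add too slowly, so that the quinone methide tautomerises to the styrene, is captured at benzofuran C3, or the product is oxidised a second time. The fallback sets out from 23 and comes back at 25, and uses only known steps. Compound 23 is oxidised with Ag2O under the same anhydrous conditions to 24 and the silver is filtered off. Water in THF is then added, a hydration that is known for guaiacyl quinone methides. The benzylic alcohol so formed should close on the aldehyde to the lactol [(3S)-5-(6-acetyl-5-{[tri(propan-2-yl)silyl]oxy}-1-benzofuran-2-yl)-6-hydroxy-2-(4-hydroxy-3-methoxyphenyl)oxan-3-yl]methyl acetate F1, a mixture of isomers at C2, C5 and C6. Pyridinium p-toluenesulfonate in toluene over 4 Å MS at 60 °C should dehydrate the lactol to the conjugated enol ether and equilibrate C2 through the benzylic cation, which should give trans 25.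

Step 11. The basic ylide may enolise the hindered heteroaryl ketone or take the acetyl group from the primary acetate. The fallback sets out from 18 and comes back at 23, and avoids any basic carbon nucleophile.
- Takai-Lombardo methylenation (Zn, CH2Br2, TiCl4, THF/CH2Cl2, 0 °C) should give (2S)-4-(6-bromo-5-{[tri(propan-2-yl)silyl]oxy}-1-benzofuran-2-yl)-2-{[3-methoxy-4-(methoxymethoxy)phenyl]methyl}pent-4-en-1-yl acetate F2.
- Anti-Markovnikov hydroboration with 9-BBN and oxidation with NaBO3·4H2O should give (2R)-4-(6-bromo-5-{[tri(propan-2-yl)silyl]oxy}-1-benzofuran-2-yl)-5-hydroxy-2-{[3-methoxy-4-(methoxymethoxy)phenyl]methyl}pentyl acetate F3.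
- Dess-Martin periodinane should oxidise it to (2R)-4-(6-bromo-5-{[tri(propan-2-yl)silyl]oxy}-1-benzofuran-2-yl)-2-{[3-methoxy-4-(methoxymethoxy)phenyl]methyl}-5-oxopentyl acetate F4.
- Stille coupling with 21 under the conditions of step 12 should give (2R)-4-[6-(1-ethoxyethenyl)-5-{[tri(propan-2-yl)silyl]oxy}-1-benzofuran-2-yl]-2-{[3-methoxy-4-(methoxymethoxy)phenyl]methyl}-5-oxopentyl acetate F5.
- The acid treatment of step 13 then converts F5 to 23.

Step 13. Cleavage of the aryl methoxymethyl ether may be slower than acid-induced loss of the acetate or degradation of the enolisable aldehyde. The fallback sets out from 22 and comes back at 23, and separates the two events. Pyridinium p-toluenesulfonate in wet acetone at rt should hydrolyse only the two enol ethers and give (2R)-4-(6-acetyl-5-{[tri(propan-2-yl)silyl]oxy}-1-benzofuran-2-yl)-2-{[3-methoxy-4-(methoxymethoxy)phenyl]methyl}-5-oxopentyl acetate F6. The phenolic acetal is then removed without water by NaHSO4 on SiO2 in CH2Cl2 at rt, which should give 23.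

**Further compounds**
F1 | step 14 | [(3S)-5-(6-acetyl-5-{[tri(propan-2-yl)silyl]oxy}-1-benzofuran-2-yl)-6-hydroxy-2-(4-hydroxy-3-methoxyphenyl)oxan-3-yl]methyl acetate | COc1cc(C2OC(O)C(c3cc4cc(O[Si](C(C)C)(C(C)C)C(C)C)c(C(C)=O)cc4o3)C[C@H]2COC(C)=O)ccc1O
F2 | step 11 | (2S)-4-(6-bromo-5-{[tri(propan-2-yl)silyl]oxy}-1-benzofuran-2-yl)-2-{[3-methoxy-4-(methoxymethoxy)phenyl]methyl}pent-4-en-1-yl acetate | C=C(C[C@H](Cc1ccc(OCOC)c(OC)c1)COC(C)=O)c1cc2cc(O[Si](C(C)C)(C(C)C)C(C)C)c(Br)cc2o1
F3 | step 11 | (2R)-4-(6-bromo-5-{[tri(propan-2-yl)silyl]oxy}-1-benzofuran-2-yl)-5-hydroxy-2-{[3-methoxy-4-(methoxymethoxy)phenyl]methyl}pentyl acetate | OCC(C[C@H](Cc1ccc(OCOC)c(OC)c1)COC(C)=O)c1cc2cc(O[Si](C(C)C)(C(C)C)C(C)C)c(Br)cc2o1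
F4 | step 11 | (2R)-4-(6-bromo-5-{[tri(propan-2-yl)silyl]oxy}-1-benzofuran-2-yl)-2-{[3-methoxy-4-(methoxymethoxy)phenyl]methyl}-5-oxopentyl acetate | O=CC(C[C@H](Cc1ccc(OCOC)c(OC)c1)COC(C)=O)c1cc2cc(O[Si](C(C)C)(C(C)C)C(C)C)c(Br)cc2o1
F5 | step 11 | (2R)-4-[6-(1-ethoxyethenyl)-5-{[tri(propan-2-yl)silyl]oxy}-1-benzofuran-2-yl]-2-{[3-methoxy-4-(methoxymethoxy)phenyl]methyl}-5-oxopentyl acetate | C=C(OCC)c1cc2oc(C(C=O)C[C@H](Cc3ccc(OCOC)c(OC)c3)COC(C)=O)cc2cc1O[Si](C(C)C)(C(C)C)C(C)C
F6 | step 13 | (2R)-4-(6-acetyl-5-{[tri(propan-2-yl)silyl]oxy}-1-benzofuran-2-yl)-2-{[3-methoxy-4-(methoxymethoxy)phenyl]methyl}-5-oxopentyl acetate | O=CC(C[C@H](Cc1ccc(OCOC)c(OC)c1)COC(C)=O)c1cc2cc(O[Si](C(C)C)(C(C)C)C(C)C)c(C(C)=O)cc2o1
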